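**Plan**
1. Retrosynthesis: the phenol silyl ether, the oxirane oxygen and the benzoate are removed last; the C5 carbinol is traced back to an exocyclic methylene and C7 to a ketone; the C3a–C4 and C6–C7 bonds are then cut together, releasing C4–C5–C6 as a 2-methylidenepropane-1,3-diyl bis-nucleophile (12) and leaving bicyclic lactone 10.
2. Enabling feature: in the seven-membered ring C3a and C7 are 1,4-related through C8a and C8, C7 bears oxygen, and C3a is allylic to the C2(CH3)=C3 bond of the five-membered ring. Joining C7 (as a carboxyl carbon) to C3a through oxygen gives a cis-fused γ-lactone (ring O–C7–C8–C8a–C3a) that is electrophilic at both ends.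
3. Forward order: the cyclopentene ring is bought (3); the temporary lactone ring is made in step 4; the seven-membered ring is closed and the lactone ring lost in step 6; the oxirane is made in step 13.
4. Stereochemistry: C8a from 3 (anti Michael addition); C8 by equilibration to the convex face of the lactone; C3a by inversion in step 6; C5 by epoxidation directed by a temporary cis C7–OH; C7 by 1,3-anti directed reduction; C2/C3 by epoxidation directed by C5–OH.

Key step: step 6

Remark: locants follow hydroazulene numbering (C1–C3 five-membered ring, C2 bearing CH3; C3a/C8a ring fusion; C4–C8 seven-membered ring, C5 carbinol, C7 ester carbon, C8 isopropyl carbon); 1, 3, 11 and 21 are taken as commercial, and the side-chain epimers of 4–9 are carried as a mixture that converges in step 4.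

**Step 1**
Reactants: 1 methyl 3-methylbutanoate
Product: 2 [(1-methoxy-3-methylbut-1-en-1-yl)oxy](trimethyl)silane (E/Z mixture)
Conditions: LiN(iPr)2, THF, −78 °C; Me3SiCl, −78 °C to rt
Reagents that add atoms: chlorotrimethylsilane, C[Si](C)(C)Cl
Why: Kinetic ester enolate formation and O-silylation should give the silyl ketene acetal (standard enolate silylation).

**Step 2**
Reactants: 2 [(1-methoxy-3-methylbut-1-en-1-yl)oxy](trimethyl)silane, 3 (4R)-4-{[tert-butyl(dimethyl)silyl]oxy}cyclopent-2-en-1-one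
Product: 6 methyl 3-methyl-2-[(1R)-4-oxocyclopent-2-en-1-yl]butanoate (side-chain C2 epimers), via silyl enol ether adduct 4 (not isolated), via silyloxy ketone 5 (not isolated)
Conditions: Me3SiOTf (5 mol %), CH2Cl2, −78 °C; 1 M HCl, THF, 0 °C; DBU (1,8-diazabicyclo[5.4.0]undec-7-ene), CH2Cl2, 0 °C, short contact
Reagents that add atoms: none
Why: Mukaiyama–Michael addition should occur anti to the silyloxy group of 3 and so set C8a, after which hydrolysis of the enol ether and E1cB loss of silanolate give the 4-substituted cyclopentenone; the side-chain centre is left uncontrolled here and is corrected in step 4.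

**Step 3**
Reactants: 6 methyl 3-methyl-2-[(1R)-4-oxocyclopent-2-en-1-yl]butanoate
Product: 7 methyl 2-[(1R)-4-hydroxy-4-methylcyclopent-2-en-1-yl]-3-methylbutanoate (carbinol epimers)
Conditions: MeMgBr, CeCl3, THF, −78 °C; aq. NH4Cl
Reagents that add atoms: methylmagnesium bromide, C[Mg]Br
Why: Organocerium-type 1,2-addition to the enone carbonyl should leave the hindered ester untouched and installs the C2 methyl group; both carbinol epimers are usable because step 4 is reversible.

**Step 4**
Reactants: 7 methyl 2-[(1R)-4-hydroxy-4-methylcyclopent-2-en-1-yl]-3-methylbutanoate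
Product: 10 (3S,3aS,6aR)-5-methyl-3-(propan-2-yl)-3,3a,4,6a-tetrahydro-2H-cyclopenta[b]furan-2-one, via cis-hydroxy ester 8 (not isolated), via epimeric lactone mixture 9 (not isolated)
Conditions: Ph3SiOReO3 (3 mol %), CH2Cl2, 0 °C to rt; then DBU, toluene, 60 °C
Reagents that add atoms: none
Why: Reversible rhenium-oxo-catalysed 1,3-transposition of the tertiary allylic alcohol ([3,3] shift of the perrhenate ester) gives the secondary alcohol and the C2=C3 alkene, only the cis isomer is drained off as the γ-lactone, and DBU should equilibrate the lactone α-carbon (C8) to the exo isopropyl epimer on the convex face of the cis-bicyclo[3.3.0] frame.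

**Step 5**
Reactants: 11 3-chloro-2-(chloromethyl)prop-1-ene
Product: 12 (2-methylidenepropane-1,3-diyl)bis(tributylstannane)
Conditions: Mg turnings, Bu3SnCl, THF, reflux
Reagents that add atoms: tributyltin chloride, CCCC[Sn](Cl)(CCCC)CCCC
Why: Barbier-type trapping of the allylic magnesium species formed in situ by the tin chloride, as in the preparation of the analogous bis-silane.

**Step 6**
Reactants: 10 (3S,3aS,6aR)-5-methyl-3-(propan-2-yl)-3,3a,4,6a-tetrahydro-2H-cyclopenta[b]furan-2-one, 12 (2-methylidenepropane-1,3-diyl)bis(tributylstannane)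
Product: 15 (3aS,8S,8aR)-2-methyl-5-methylidene-8-(propan-2-yl)-3a,4,5,6,8,8a-hexahydroazulen-7(1H)-one, via distannyl ester 13 (not isolated), via dilithio carboxylate 14 (not isolated)
Conditions: Pd2(dba)3 (2.5 mol %), P(2-furyl)3 (10 mol %), LiCl, THF, 60 °C; then MeLi (2.2 equiv), −78 to 0 °C; aq. NH4Cl
Reagents that add atoms: none
Why: Proposed new method: zerovalent palladium ionises the allylic lactone C3a–O bond of 10 with inversion, one allyl–tin bond of 12 transmetalates, and reductive elimination joins C4 to the less hindered secondary terminus C3a on the palladium face, so the lactone oxygen (cis to the side chain) is replaced with overall inversion and C4 ends trans to the C8a substituent while the C2=C3 alkene is kept. MeLi then cleaves the stannyl ester and exchanges the remaining allyl–tin bond for lithium faster than it adds to the carboxylate, and the allyllithium terminus C6 adds to the lithium carboxylate carbon C7 to give a dilithium gem-diolate that collapses to ketone 15 on work-up. The closest known reaction types are the Stille allyl–allyl coupling of allylic carboxylates (inversion at the electrophile), the anti opening of vinyl lactones by organocopper reagents, and the Parham-type addition of an organolithium to a lithium carboxylate; their use in one pot as a lactone-to-cycloheptanone (4+3) annulation is the new element. The seven-membered ring is closed in the second event by 7-exo-trig addition of C6 to the carboxylate carbon, whereas the first event opens the temporary lactone ring. The only new stereocentre, C3a, is fixed by the stereospecific anti displacement, and C8 is untouched because the carboxylate α-carbon is not deprotonated under these conditions. The step needs coupling at C3a and not at C2, which the methyl group on the tertiary terminus should secure, and mono-coupling of 12, which a slight excess should secure.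

**Step 7**
Reactants: 15 (3aS,8S,8aR)-2-methyl-5-methylidene-8-(propan-2-yl)-3a,4,5,6,8,8a-hexahydroazulen-7(1H)-one
Product: 16 (3aS,7R,8S,8aR)-2-methyl-5-methylidene-8-(propan-2-yl)-1,3a,4,5,6,7,8,8a-octahydroazulen-7-ol
Conditions: LiBH(s-Bu)3, THF, −78 °C; aq. NH4Cl
Reagents that add atoms: none
Why: The bulky hydride should attack from the less hindered equatorial direction and give the axial alcohol cis to the C8 isopropyl group, which is wanted only as a directing group for step 8.

**Step 8**
Reactants: 16 (3aS,7R,8S,8aR)-2-methyl-5-methylidene-8-(propan-2-yl)-1,3a,4,5,6,7,8,8a-octahydroazulen-7-ol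
Product: 17 (3aS,5R,7R,8S,8aR)-2-methyl-8-(propan-2-yl)-3a,4,6,7,8,8a-hexahydro-1H-spiro[azulene-5,2'-oxiran]-7-ol
Conditions: VO(acac)2 (5 mol %), t-BuOOH, CH2Cl2, 0 °C to rt
Reagents that add atoms: tert-butyl hydroperoxide, CC(C)(C)OO
Why: Vanadium-catalysed hydroxyl-directed epoxidation should deliver oxygen to the homoallylic exocyclic alkene on the face of the C7–OH (setting C5) and leave the remote, undirected C2=C3 alkene alone.

**Step 9**
Reactants: 17 (3aS,5R,7R,8S,8aR)-2-methyl-8-(propan-2-yl)-3a,4,6,7,8,8a-hexahydro-1H-spiro[azulene-5,2'-oxiran]-7-ol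
Product: 18 (3aS,5R,7R,8S,8aR)-2,5-dimethyl-8-(propan-2-yl)-1,3a,4,5,6,7,8,8a-octahydroazulene-5,7-diol
Conditions: LiAlH4, THF, 0 °C to rt
Reagents that add atoms: none
Why: Hydride opens the spiro-epoxide at its CH2 terminus (SN2), which turns it into the C5 methyl carbinol without touching the stereocentre.

**Step 10**
Reactants: 18 (3aS,5R,7R,8S,8aR)-2,5-dimethyl-8-(propan-2-yl)-1,3a,4,5,6,7,8,8a-octahydroazulene-5,7-diol
Product: 19 (3aS,5R,8S,8aR)-5-hydroxy-2,5-dimethyl-8-(propan-2-yl)-3a,4,5,6,8,8a-hexahydroazulen-7(1H)-one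
Conditions: Dess–Martin periodinane, pyridine, CH2Cl2, 0 °C
Reagents that add atoms: none
Why: Only the secondary alcohol can be oxidised, which removes the temporary C7 configuration under buffered, non-enolising conditions.

**Step 11**
Reactants: 19 (3aS,5R,8S,8aR)-5-hydroxy-2,5-dimethyl-8-(propan-2-yl)-3a,4,5,6,8,8a-hexahydroazulen-7(1H)-one
Product: 20 (3aS,5R,7S,8S,8aR)-2,5-dimethyl-8-(propan-2-yl)-1,3a,4,5,6,7,8,8a-octahydroazulene-5,7-diol
Conditions: Me4NBH(OAc)3, AcOH/MeCN, −30 °C
Reagents that add atoms: none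
Why: Saksena–Evans reduction delivers hydride intramolecularly from the boron bound to the C5–OH, so the new C7–OH should end anti to C5–OH and trans to the isopropyl group.

**Step 12**
Reactants: 20 (3aS,5R,7S,8S,8aR)-2,5-dimethyl-8-(propan-2-yl)-1,3a,4,5,6,7,8,8a-octahydroazulene-5,7-diol, 21 4-{[tert-butyl(dimethyl)silyl]oxy}benzoic acid
Product: 22 (3aS,5R,7S,8S,8aR)-5-hydroxy-2,5-dimethyl-8-(propan-2-yl)-1,3a,4,5,6,7,8,8a-octahydroazulen-7-yl 4-{[tert-butyl(dimethyl)silyl]oxy}benzoate
Conditions: EDC·HCl, DMAP (4-(dimethylamino)pyridine), CH2Cl2, rt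
Reagents that add atoms: none
Why: Steglich esterification should acylate the secondary C7–OH only, the tertiary C5–OH being too hindered.

**Step 13**
Reactants: 22 (3aS,5R,7S,8S,8aR)-5-hydroxy-2,5-dimethyl-8-(propan-2-yl)-1,3a,4,5,6,7,8,8a-octahydroazulen-7-yl 4-{[tert-butyl(dimethyl)silyl]oxy}benzoate
Product: 23 (2R,3S,3aS,5R,7S,8S,8aR)-2,3-epoxy-5-hydroxy-2,5-dimethyl-8-(propan-2-yl)decahydroazulen-7-yl 4-{[tert-butyl(dimethyl)silyl]oxy}benzoate
Conditions: VO(acac)2 (5 mol %), t-BuOOH, CH2Cl2, rt
Reagents that add atoms: tert-butyl hydroperoxide, CC(C)(C)OO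
Why: Vanadium-catalysed epoxidation directed by the axial tertiary C5–OH (bishomoallylic) should deliver oxygen to the face of C2=C3 on the side of C4, which sets C2 and C3.

**Step 14**
Reactants: 23 (2R,3S,3aS,5R,7S,8S,8aR)-2,3-epoxy-5-hydroxy-2,5-dimethyl-8-(propan-2-yl)decahydroazulen-7-yl 4-{[tert-butyl(dimethyl)silyl]oxy}benzoate
Product: 24 (2R,3S,3aS,5R,7S,8S,8aR)-2,3-epoxy-5-hydroxy-2,5-dimethyl-8-(propan-2-yl)decahydroazulen-7-yl 4-hydroxybenzoate
Conditions: Bu4NF, AcOH, THF, 0 °C
Reagents that add atoms: none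
Why: Buffered fluoride cleaves the aryl silyl ether and should leave the hindered benzoate and the epoxide intact.

**Compound list**
1 | methyl 3-methylbutanoate | CC(C)CC(=O)OC | starting material
2 | [(1-methoxy-3-methylbut-1-en-1-yl)oxy](trimethyl)silane (E/Z mixture) | CC(C)C=C(OC)O[Si](C)(C)C | intermediate
3 | (4R)-4-{[tert-butyl(dimethyl)silyl]oxy}cyclopent-2-en-1-one | O=C1C=C[C@H](O[Si](C)(C)C(C)(C)C)C1 | starting material
4 | methyl 2-[(1S,5R)-5-{[tert-butyl(dimethyl)silyl]oxy}-3-[(trimethylsilyl)oxy]cyclopent-2-en-1-yl]-3-methylbutanoate (side-chain epimers) | CC(C)C(C(=O)OC)[C@@H]1C=C(O[Si](C)(C)C)C[C@H]1O[Si](C)(C)C(C)(C)C | intermediate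
5 | methyl 2-[(1S,2R)-2-{[tert-butyl(dimethyl)silyl]oxy}-4-oxocyclopentyl]-3-methylbutanoate (side-chain epimers) | CC(C)C(C(=O)OC)[C@@H]1CC(=O)C[C@H]1O[Si](C)(C)C(C)(C)C | intermediate
6 | methyl 3-methyl-2-[(1R)-4-oxocyclopent-2-en-1-yl]butanoate (side-chain epimers) | CC(C)C(C(=O)OC)[C@@H]1CC(=O)C=C1 | intermediate
7 | methyl 2-[(1R)-4-hydroxy-4-methylcyclopent-2-en-1-yl]-3-methylbutanoate (carbinol and side-chain epimers) | CC(C)C(C(=O)OC)[C@@H]1CC(C)(O)C=C1 | intermediate
8 | methyl 2-[(1S,2R)-2-hydroxy-4-methylcyclopent-3-en-1-yl]-3-methylbutanoate (side-chain epimers) | CC(C)C(C(=O)OC)[C@@H]1CC(C)=C[C@@H]1O | intermediate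
9 | (3aS,6aR)-5-methyl-3-(propan-2-yl)-3,3a,4,6a-tetrahydro-2H-cyclopenta[b]furan-2-one (C3 epimers) | CC(C)C1[C@@H]2CC(C)=C[C@@H]2OC1=O | intermediate
10 | (3S,3aS,6aR)-5-methyl-3-(propan-2-yl)-3,3a,4,6a-tetrahydro-2H-cyclopenta[b]furan-2-one | CC(C)[C@H]1[C@@H]2CC(C)=C[C@@H]2OC1=O | intermediate
11 | 3-chloro-2-(chloromethyl)prop-1-ene | ClCC(=C)CCl | starting material
12 | (2-methylidenepropane-1,3-diyl)bis(tributylstannane) | C=C(C[Sn](CCCC)(CCCC)CCCC)C[Sn](CCCC)(CCCC)CCCC | intermediate
13 | tributylstannyl (2S)-3-methyl-2-[(1R,2S)-4-methyl-2-{2-[(tributylstannyl)methyl]prop-2-en-1-yl}cyclopent-3-en-1-yl]butanoate | CC(C)[C@H](C(=O)O[Sn](CCCC)(CCCC)CCCC)[C@@H]1CC(C)=C[C@H]1CC(=C)C[Sn](CCCC)(CCCC)CCCC | intermediate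
14 | lithium (2S)-2-[(1R,2S)-2-[2-(lithiomethyl)prop-2-en-1-yl]-4-methylcyclopent-3-en-1-yl]-3-methylbutanoate | CC(C)[C@H](C(=O)O[Li])[C@@H]1CC(C)=C[C@H]1CC(=C)C[Li] | intermediate
15 | (3aS,8S,8aR)-2-methyl-5-methylidene-8-(propan-2-yl)-3a,4,5,6,8,8a-hexahydroazulen-7(1H)-one | CC(C)[C@H]1[C@@H]2CC(C)=C[C@H]2CC(=C)CC1=O | intermediate
16 | (3aS,7R,8S,8aR)-2-methyl-5-methylidene-8-(propan-2-yl)-1,3a,4,5,6,7,8,8a-octahydroazulen-7-ol | CC(C)[C@H]1[C@@H]2CC(C)=C[C@H]2CC(=C)C[C@H]1O | intermediate
17 | (3aS,5R,7R,8S,8aR)-2-methyl-8-(propan-2-yl)-3a,4,6,7,8,8a-hexahydro-1H-spiro[azulene-5,2'-oxiran]-7-ol | CC(C)[C@H]1[C@@H]2CC(C)=C[C@H]2C[C@@]3(OC3)C[C@H]1O | intermediate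
18 | (3aS,5R,7R,8S,8aR)-2,5-dimethyl-8-(propan-2-yl)-1,3a,4,5,6,7,8,8a-octahydroazulene-5,7-diol | CC(C)[C@H]1[C@@H]2CC(C)=C[C@H]2C[C@@](C)(O)C[C@H]1O | intermediate
19 | (3aS,5R,8S,8aR)-5-hydroxy-2,5-dimethyl-8-(propan-2-yl)-3a,4,5,6,8,8a-hexahydroazulen-7(1H)-one | CC(C)[C@H]1[C@@H]2CC(C)=C[C@H]2C[C@@](C)(O)CC1=O | intermediate
20 | (3aS,5R,7S,8S,8aR)-2,5-dimethyl-8-(propan-2-yl)-1,3a,4,5,6,7,8,8a-octahydroazulene-5,7-diol | CC(C)[C@H]1[C@@H]2CC(C)=C[C@H]2C[C@@](C)(O)C[C@@H]1O | intermediate
21 | 4-{[tert-butyl(dimethyl)silyl]oxy}benzoic acid | O=C(O)c1ccc(O[Si](C)(C)C(C)(C)C)cc1 | starting material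
22 | (3aS,5R,7S,8S,8aR)-5-hydroxy-2,5-dimethyl-8-(propan-2-yl)-1,3a,4,5,6,7,8,8a-octahydroazulen-7-yl 4-{[tert-butyl(dimethyl)silyl]oxy}benzoate | CC(C)[C@H]1[C@@H]2CC(C)=C[C@H]2C[C@@](C)(O)C[C@@H]1OC(=O)c1ccc(O[Si](C)(C)C(C)(C)C)cc1 | intermediate
23 | (2R,3S,3aS,5R,7S,8S,8aR)-2,3-epoxy-5-hydroxy-2,5-dimethyl-8-(propan-2-yl)decahydroazulen-7-yl 4-{[tert-butyl(dimethyl)silyl]oxy}benzoate | CC(C)[C@H]1[C@@H]2C[C@@]3(C)O[C@H]3[C@H]2C[C@@](C)(O)C[C@@H]1OC(=O)c1ccc(O[Si](C)(C)C(C)(C)C)cc1 | intermediate
24 | (2R,3S,3aS,5R,7S,8S,8aR)-2,3-epoxy-5-hydroxy-2,5-dimethyl-8-(propan-2-yl)decahydroazulen-7-yl 4-hydroxybenzoate (CNP0245441.1) | CC(C)[C@H]1[C@@H]2C[C@@]3(C)O[C@H]3[C@H]2C[C@@](C)(O)C[C@@H]1OC(=O)c1ccc(O)cc1 | target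

**Totals**
Total step count: 14. Longest linear sequence: 13 (steps 1–4 and 6–14; step 5 is a one-step branch).

**Steps most likely to fail**

Step 6 (proposed new method). The allylpalladium intermediate may couple at the tertiary terminus or lose a proton to give a cyclopentadiene. In the second stage the allyllithium may be quenched, or methyl addition may compete with ring closure. The fallback is stepwise and uses known reactions. It sets out from 10, which is opened anti at C3a by the cuprate [CH2=C(CH2SiMe3)CH2]2CuLi (from the Grignard reagent of 2-(chloromethyl)-3-(trimethylsilyl)prop-1-ene and CuBr·SMe2, THF, −78 °C) to give (2S)-3-methyl-2-[(1R,2S)-4-methyl-2-{2-[(trimethylsilyl)methyl]prop-2-en-1-yl}cyclopent-3-en-1-yl]butanoic acid F1. Oxalyl chloride converts this into (2S)-3-methyl-2-[(1R,2S)-4-methyl-2-{2-[(trimethylsilyl)methyl]prop-2-en-1-yl}cyclopent-3-en-1-yl]butanoyl chloride F2. Intramolecular Hosomi–Sakurai acylation of the allylsilane (SnCl4, CH2Cl2, −78 °C) then closes the seven-membered ring and comes back to the route at 15.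

Step 13. Facial selectivity may be poor if the tertiary hydroxyl does not reach the alkene, so that undirected attack from the face away from C4 competes, and oxygen transfer may be slow. The fallback changes from substrate direction to catalyst control. It sets out from 22, which is epoxidised with the fructose-derived Shi ketone catalyst 1,2:4,5-di-O-isopropylidene-erythro-2,3-hexodiulo-2,6-pyranose (the enantiomer matched to the required face) and KHSO5 in buffered MeCN/dimethoxymethane/water. It comes back to the route at 23 and makes no new compound.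

Step 4. The allylic perrhenate may lose water to a cyclopentadiene, and the trans carbinol may not be funnelled completely into the lactone. The fallback replaces the redox-neutral transposition by an oxidative transposition and a reduction. It sets out from 7, which pyridinium chlorochromate (C5H5NH[CrO3Cl], CH2Cl2, Babler–Dauben transposition) converts into methyl 3-methyl-2-[(1S)-4-methyl-2-oxocyclopent-3-en-1-yl]butanoate F3. Luche reduction (NaBH4, CeCl3, MeOH, −40 °C) anti to the side chain then gives the cis alcohol and comes back to the route at 8, which DBU lactonises and equilibrates to 10 as in step 4.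

**Further compounds**
F1 | step 6 | (2S)-3-methyl-2-[(1R,2S)-4-methyl-2-{2-[(trimethylsilyl)methyl]prop-2-en-1-yl}cyclopent-3-en-1-yl]butanoic acid | CC(C)[C@H](C(=O)O)[C@@H]1CC(C)=C[C@H]1CC(=C)C[Si](C)(C)C
F2 | step 6 | (2S)-3-methyl-2-[(1R,2S)-4-methyl-2-{2-[(trimethylsilyl)methyl]prop-2-en-1-yl}cyclopent-3-en-1-yl]butanoyl chloride | CC(C)[C@H](C(=O)Cl)[C@@H]1CC(C)=C[C@H]1CC(=C)C[Si](C)(C)C
F0 | step 13 | none | none
F3 | step 4 | methyl 3-methyl-2-[(1S)-4-methyl-2-oxocyclopent-3-en-1-yl]butanoate (side-chain epimers) | CC(C)C(C(=O)OC)[C@@H]1CC(C)=CC1=O
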